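(The earlier runs and the new flask were generated by integration with made-up constants.)

Which flask ends with more Z after 5.0 min, midnight or summer, and how much does each hold?

| flask | D | G | remark | time |
|---|---|---|---|---|
| amber | 0.20 M | 0.31 equiv | run made earlier |  |
| grey | 0.20 M | 0.32 equiv | run made earlier |  |
| teal | 0.20 M | 0.44 equiv | run made earlier |  |
| midnight | 0.20 M | 0.250 equiv |  | 5.0 min |
| summer | 0.20 M | 0.500 equiv |  | 5.0 min |

- amber (time / min: Z / %, D / %): 0.250: 21.5, 76.0; 0.500: 23.9, 70.9; 1.00: 23.1, 69.1; 2.00: 23.0, 69.9; 4.00: 23.6, 68.1
- grey (time / min: Z / %, D / %): 0.250: 22.4, 75.6; 0.500: 25.3, 70.4; 1.00: 25.3, 69.3; 2.00: 24.2, 67.5; 4.00: 24.3, 69.6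
- teal (time / min: Z / %, D / %): 0.250: 28.0, 68.1; 0.500: 34.0, 61.1; 1.00: 36.8, 54.9; 2.00: 34.3, 57.3; 4.00: 33.3, 56.1

(standard deviation of a reading: 1 percentage point)

- steps under discussion: D + G -> Z + Q; Z <-> L

- which one finishes higher in amount of Z, in percent of the D charged ("neither" within 2 percentage points) (midnight / summer / neither)
- amount of Z at the end, in percent of the D charged, midnight
- amount of Z at the end, in percent of the D charged, summer

G reacts with D to give Z and Q, and Z turns into L and back. The teal run has lost 43.9 % of its D at 4.00 min on 0.44 equiv of G. So G is the limiting reagent there, and I take each G to make one Z.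

Two extreme flasks are easy. In the first, Z never turns into L, so Z equals the G charged: 25.0 % in midnight and 50.0 % in summer. In the second, Z passes wholly into L and Z ends at nothing. The runs lie nearer the first. Pooled over the last two readings of amber, grey and teal, I read 0.760: the Z share, Z at the plateau over G charged. Amber gives 0.752 and teal 0.768, so within the scatter it does not move with the charge.

I therefore reckon L as a correction to the first extreme: 5.99 % in midnight and 12.0 % in summer. That leaves 19.0 % and 38.0 % of Z. Teal's Z readings are flat within the scatter from 2.00 min, sooner than the time asked, so I expect both flasks to have reached their plateau. Summer should lead by 19 percentage points, more than the margin.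

The forecast says summer, with 19 % for midnight and 38.2 % for summer, from a final share of Z “which is independent of loading”. Its figures lie close to mine.

The flasks give summer as the higher, with 18.9 % of Z in midnight and 37.9 % in summer.

    D + G → Z + Q (k = 0.510 M⁻¹ s⁻¹)
    Z ⇌ L (K = 0.320, k = 0.0130 s⁻¹)

The relaxation half-life of Z and L in midnight is 0.215 min, far shorter than the 5.0 min asked. Midnight holds 18.9 % of Z at 2.50 min and 18.9 % at 50.0 min. The Z share times the charge stands at 38.0 % for summer. For the neighbour of midnight with 0.620 equiv of G it gives 47.1 %, and that flask holds 47.0 % of Z.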